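**One step.** In a one-step world, electrophile plus nucleophile giving product with c(nucleophile) held, the negative logarithm of the fraction of electrophile left rises straight with time, at a slope proportional to c(nucleophile). This is the bench rule of a pseudo-first-order reaction.

| flask | electrophile | nucleophile | remark | time |
|---|---|---|---|---|
| dusk | 13 mM | 40 mM | run made earlier |  |
| spring | 40 mM | 40 mM | run made earlier |  |
| delta | 20 mM | 40.0 mM |  | 40 h |
| zeta | 20 mM | 80.0 mM |  | 40 h |

| run | time / h | electrophile / % | product / % |
|---|---|---|---|
| dusk | 0.500 | 100.0 | 2.9 |
| dusk | 1.50 | 95.9 | 4.2 |
| dusk | 3.00 | 92.9 | 9.4 |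
| dusk | 4.00 | 87.8 | 12.2 |
| dusk | 6.00 | 86.1 | 14.2 |
| dusk | 8.00 | 81.9 | 17.4 |
| spring | 1.33 | 96.9 | 5.2 |
| spring | 2.50 | 92.9 | 9.1 |
| spring | 4.00 | 90.0 | 11.1 |
| spring | 5.00 | 88.6 | 11.9 |
| spring | 6.00 | 88.1 | 13.2 |
| spring | 8.00 | 84.9 | 15.9 |

(each reading ± 1 percentage point)

1. part of the electrophile that has reacted at the end, delta
2. part of the electrophile that has reacted at the end, zeta
3. what raising the concentration of nucleophile from its lowest to its highest value here does to the part of the electrophile that has reacted (changes below 5 percentage points count as none) (no change / it falls / it rises)

- steps thought possible: nucleophile <-> dormant form; electrophile + nucleophile -> acid set free + product; nucleophile + acid set free <-> protonated nucleophile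

**Late slope.** Both runs bend early, so we take the stretch from 4.00 h to 8.00 h, where the logarithm climbs at 0.0174 /h in dusk and 0.0146 /h in spring. Their mean divided by the charged c(nucleophile) is what we carry, the late slope s, 0.400 /M/h, a reading with the scatter of its readings.

**The rule.** Taking s × c(nucleophile) × time as the logarithm, our first figures for 40 h are 47.2% for delta and 72.2% for zeta.

**The border.** The rule needs c(nucleophile) held. But each product uses one nucleophile, and the acid set free can protonate another, so we count two lost from the pool of free and dormant nucleophile. The ratio r, two c(electrophile) over c(nucleophile) as charged, is 1.00 in delta and 0.500 in zeta. The pool share at conversion x is then one minus r times x, which is far from held.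

**Mean pool.** We replace the falling pool by its mean, one minus r times x divided by two, and multiply the logarithm by it. That gives 38.6% and 64.9%. A second pass moves these to 40.3% and 65.7%, which we commit to, so the mean pool lowers the first figures by 6.9 percentage points in delta and 6.4 points in zeta.

**The forecast.** It gives 43% (31% to 56%) for delta, 70% (51% to 85%) for zeta, and says it rises. Its ground: “Each product removes two nucleophiles, one reacted and one protonated”. Both figures stand above ours .

**The flask.** Delta gives 39.3% and zeta 64.9%; the answer on the trend is it rises, by 26 points. In delta at 40.0 h, protonated nucleophile stands at 7.42 mM beside 7.85 mM of product.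

    nucleophile ⇌ dormant form (K = 1.70, k = 2.10 × 10⁻⁵ /s)
    electrophile + nucleophile → acid set free + product (k = 2.40 × 10⁻⁴ /M/s)
    nucleophile + acid set free ⇌ protonated nucleophile, settled at all times (K = 2100 /M)

**A neighbour.** Take zeta with 20 mM of nucleophile, where r is 2.00. The late slope gives 27.4%, the mean pool brings that to 20.7%, and this flask gives 21.6%.

The data were generated by integration from invented constants, and the scatter is random.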